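**Plan**

- Retrosynthesis: remove the acetate, cut C13=C14 with C13–CH3 and C14–C15 (alkyne carbometalation) and C12–C13 (one-carbon homologations) back to a cis-fused γ-lactone C8–O–C12(=O). Then cut C8–O and C9–C11 back to a bicyclic 7,8-epoxy-9-ketone, open ring A at C3–C4, and cut C10–CH3 and C10–C1 to reach (S)-carvone.
- Enabling feature: the gem-dimethyl carbon C4 is bonded to the ring-fusion CH C5 of ring B, so C5, C4, one C4 methyl and the other as =CH2 are the ring carbon and isopropenyl group of carvone. A three-carbon arm on C10 ends at C3, 1,6 to C4, so Markovnikov hydroalkylation of the isopropenyl group by the C3–iodine bond closes ring A and makes quaternary C4 in one event, leaving no function in ring A.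
- Forward: ring B is carvone (its ten carbons become C4–C10, C17, C18, C19). Two alkylations build C10, the enone is masked as its epoxide, ring A is closed last (step 5), Wharton/Claisen/lactonisation set C9 and C8, and the chain is grown from C12 to C15.
- Stereochemistry: C5 from (S)-carvone; C10 from the alkylation order (CH3 enters anti to isopropenyl, giving the cis ring fusion); the oxirane forms anti to isopropenyl and its C7–O bond is relayed to C9 by a suprafacial [3,3] shift and to C8 by the cis-lactone tether; 13E from syn-carboalumination.

Key step: step 5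

Remark: as drawn, the target is a cis-fused labdane, (1R,2S,4aR,8aS) in decalin numbering: H-5, CH3-20, the C9 side chain and the 8-hydroxyl lie on one face and CH3-17 on the other. Labdane numbering is used throughout (ring A = C1–C5, C10; ring B = C5–C10; side chain C11–C16; CH3-17 on C8; CH3-18/19 on C4; CH3-20 on C10).

**Route**

Step 1
Reactants: 1 (S)-(+)-carvone
Product: 3 6-(3-chloropropyl)carvone (C6 epimers; trans drawn), via lithium dienolate of carvone 2 (not isolated)
Conditions: LiN(i-Pr)2, THF, −78 °C; then ClCH2CH2CH2I, DMPU, −78 to −20 °C
Reagents that add atoms: 1-chloro-3-iodopropane, ClCCCI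
Why: Kinetic deprotonation at the α′-CH2 (C10) gives the cross-conjugated lithium dienolate, which is C-alkylated at the iodide end of the dihalide only (enolate alkylation); the C10 configuration made here is erased in step 2.

Step 2
Reactants: 3 6-(3-chloropropyl)carvone
Product: 5 6-(3-chloropropyl)-6-methylcarvone (CH3 trans to isopropenyl), via lithium enolate of chloropropylcarvone 4 (not isolated)
Conditions: LiN(i-Pr)2, THF, −78 °C; then MeI, −78 to 0 °C
Reagents that add atoms: iodomethane, IC
Why: Re-enolisation makes C10 planar and iodomethane should attack anti to the neighbouring isopropenyl group (diastereoselective enolate alkylation, as in the sequential dialkylation of carvone), so CH3-20 ends trans and the chloropropyl arm cis to the C4 unit, which is the cis ring fusion of the target; the chloride is inert to the enolate at low temperature.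

Step 3
Reactants: 5 6-(3-chloropropyl)-6-methylcarvone
Product: 6 chloro epoxy ketone (oxirane trans to isopropenyl)
Conditions: 30% H2O2, NaOH (cat.), MeOH, 0 °C
Reagents that add atoms: hydrogen peroxide, OO
Why: Weitz–Scheffer epoxidation: hydroperoxide adds to C7 axially and anti to the C5 isopropenyl group, as in carvone itself, so the oxirane lies on the CH3-20 face; the isopropenyl group and the chloride do not react, and the enone C=C is removed before the radical step.

Step 4
Reactants: 6 chloro epoxy ketone
Product: 7 iodo epoxy ketone
Conditions: NaI, acetone, reflux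
Reagents that add atoms: sodium iodide, [Na+].[I-]
Why: Finkelstein exchange at the unhindered primary chloride, driven by precipitation of NaCl, gives the iodide that nickel can activate; the neutral medium should leave the epoxy ketone alone.

Step 5
Reactants: 7 iodo epoxy ketone
Product: 8 cis-fused bicyclic 7,8-epoxy-9-ketone (rings A and B complete)
Conditions: Mn(dpm)3 (0.3 equiv), Ni(acac)2 (0.1 equiv), PhSiH3, K2CO3, (CF3)2CHOH, ClCH2CH2Cl, 25 °C, 0.01 M, slow addition of 7
Reagents that add atoms: none
Why: Proposed new method: a manganese hydride formed from Mn(dpm)3 and PhSiH3 transfers a hydrogen atom to the =CH2 terminus of the isopropenyl group, so that this carbon becomes the second methyl on C4 and C4 becomes a tertiary radical, while low-valent nickel inserts into the primary C3–iodine bond; the alkylnickel captures the C4 radical and C(sp3)–C(sp3) reductive elimination forms the C3–C4 bond, the closest known reaction being the intermolecular Mn/Ni dual-catalytic Markovnikov hydroalkylation of 1,1-disubstituted alkenes with primary alkyl iodides, which forms quaternary carbons. Ring A closes as a six-membered ring by reductive elimination from a seven-membered nickelacycle (C3–Ni–C4), formally a 6-exo-tet alkylation of the C4 radical and not a radical addition to a π bond. No new stereocentre arises because C4 carries two methyl groups; the cis ring fusion is already fixed by C5 (carvone) and C10 (step 2), whose cis arms hold C3 and C4 within bonding distance. The step needs hydrogen-atom transfer to one alkene only, Markovnikov selectivity, and ring closure faster than reduction of the radical or of the carbon–iodine bond; the substrate secures these by having the isopropenyl group as its only C=C (the enone is masked as the epoxide), by the tertiary over primary radical stability, and by the 1,6-relationship of C4 and C3 under high dilution.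

Step 6
Reactants: 8 bicyclic epoxy ketone
Product: 10 allylic alcohol (7-OH on the CH3-20 face; C8=C9), via epoxy hydrazone 9 (not isolated)
Conditions: N2H4·H2O, AcOH (cat.), MeOH, 0 to 40 °C
Reagents that add atoms: none
Why: Wharton transposition: the epoxy hydrazone opens to a vinyl diazene that loses N2, moving the double bond to C8=C9 and leaving the former oxirane oxygen as the 7-hydroxyl with unchanged configuration, since the C7–O bond is never broken; hydrazine is small enough to reach the hindered C9 carbonyl.

Step 7
Reactants: 10 allylic alcohol
Product: 12 N,N-dimethylamide (CH2CONMe2 on C9, cis to CH3-20; C7=C8), via ketene N,O-acetal 11 (not isolated)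
Conditions: MeC(OMe)2NMe2, xylene, 140 °C
Reagents that add atoms: N,N-dimethylacetamide dimethyl acetal, CC(OC)(OC)N(C)C
Why: Eschenmoser–Claisen rearrangement: the ketene N,O-acetal rearranges suprafacially through a six-membered transition state, so the new C9–C11 bond forms on the face that held the C7–O bond (cis to CH3-20) and the alkene moves to C7=C8; the intramolecular [3,3] shift tolerates the neopentyl position next to C10.

Step 8
Reactants: 12 N,N-dimethylamide
Product: 14 cis-fused γ-lactone (C8–O–C12=O), via cyclic iminium ether trifluoroacetate 13 (not isolated)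
Conditions: CF3CO2H/CH2Cl2 (1:2), 0 °C to rt; then H2O
Reagents that add atoms: water, O
Why: Acid-mediated lactonisation of a γ,δ-unsaturated amide: Markovnikov protonation at C7 gives the tertiary C8 cation, which the amide oxygen captures through a five-membered ring on the face of the C11 arm; the cis-fused lactone is the only one that keeps CH3-17 away from CH3-20, so C8 receives its oxygen cis to C11, and water then hydrolyses the iminium ether.

Step 9
Reactants: 14 γ-lactone
Product: 15 γ-lactol (anomer mixture)
Conditions: i-Bu2AlH, CH2Cl2, −78 °C
Reagents that add atoms: none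
Why: Partial reduction of a lactone with i-Bu2AlH at low temperature stops at the aluminium hemiacetal, which gives the lactol on work-up (standard lactone-to-lactol reduction).

Step 10
Reactants: 15 γ-lactol
Product: 17 δ-lactol (C13 hemiacetal closed onto the 8-oxygen), via methyl enol ether 16 (not isolated)
Conditions: Ph3P(CH2OMe)Cl, KN(SiMe3)2, THF, 0 °C to rt; then 1 M HCl, THF, rt
Reagents that add atoms: (methoxymethyl)triphenylphosphonium chloride, COC[P+](c1ccccc1)(c1ccccc1)c1ccccc1.[Cl-]; water, O
Why: Wittig methoxymethylenation of the open hydroxy aldehyde form, followed by acid hydrolysis of the enol ether, is a one-carbon homologation that makes C12 a methylene and C13 the aldehyde, which the 8-hydroxyl traps as the six-membered lactol; no stereocentre is involved.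

Step 11
Reactants: 17 δ-lactol
Product: 18 terminal alkyne (C13≡C14) with free 8-hydroxyl
Conditions: MeC(O)C(N2)P(O)(OMe)2, K2CO3, MeOH, rt
Reagents that add atoms: dimethyl (1-diazo-2-oxopropyl)phosphonate, COP(=O)(OC)C(=[N+]=[N-])C(C)=O
Why: Ohira–Bestmann (Seyferth–Gilbert) homologation of the aldehyde form of the lactol under mild carbonate conditions gives the terminal alkyne without touching the tertiary alcohol.

Step 12
Reactants: 18 terminal alkyne
Product: 20 (13E)-8,15-diol, via alkenylalane 19 (not isolated)
Conditions: Me3Al (4 equiv), Cp2ZrCl2 (0.3 equiv), CH2Cl2, 0 °C to rt; then (CH2O)n, THF, rt; aqueous Rochelle salt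
Reagents that add atoms: trimethylaluminium, C[Al](C)C; formaldehyde (as paraformaldehyde), C=O
Why: Negishi zirconium-catalysed carboalumination adds CH3 and Al syn across the terminal alkyne with the methyl on C13, and hydroxymethylation of the alkenylalane proceeds with retention, so the 13E alkene should form as a single isomer; the tertiary hydroxyl is carried as its aluminium alkoxide.

Step 13
Reactants: 20 (13E)-8,15-diol
Product: 21 CNP0268033.2 (target)
Conditions: Ac2O, pyridine, CH2Cl2, 0 °C to rt
Reagents that add atoms: acetic anhydride, CC(=O)OC(C)=O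
Why: Acetylation with Ac2O/pyridine is selective for the primary allylic hydroxyl because the tertiary 8-hydroxyl is too hindered to react under these conditions.

**Compound list**

1 | (S)-(+)-carvone, (5S)-2-methyl-5-(prop-1-en-2-yl)cyclohex-2-en-1-one | CC1=CC[C@H](C(C)=C)CC1=O | starting material
2 | lithium dienolate of carvone (C9–OLi, C10=C9) | CC1=CC[C@H](C(C)=C)C=C1O[Li] | intermediate (not isolated)
3 | 6-(3-chloropropyl)carvone, C6 epimer mixture (trans epimer drawn) | CC1=CC[C@H](C(C)=C)[C@@H](CCCCl)C1=O | intermediate
4 | lithium enolate of 3 (tetrasubstituted C9=C10) | CC1=CC[C@H](C(C)=C)C(CCCCl)=C1O[Li] | intermediate (not isolated)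
5 | 6-(3-chloropropyl)-6-methylcarvone, CH3 trans and chloropropyl cis to isopropenyl | CC1=CC[C@H](C(C)=C)[C@](C)(CCCCl)C1=O | intermediate
6 | 2,3-epoxide of 5, oxirane trans to isopropenyl and cis to the C10 methyl | O=C1[C@@]2(C)O[C@H]2C[C@H](C(C)=C)[C@]1(C)CCCCl | intermediate
7 | iodide corresponding to 6 (3-iodopropyl arm) | O=C1[C@@]2(C)O[C@H]2C[C@H](C(C)=C)[C@]1(C)CCCI | intermediate
8 | cis-fused 4,4,8,10-tetramethyldecalin-9-one 7,8-epoxide, oxirane on the face of CH3-20 and H-5 | O=C1[C@@]2(C)CCCC(C)(C)[C@H]2C[C@@H]3O[C@]13C | intermediate
9 | hydrazone of 8 at C9 | NN=C1[C@@]2(C)CCCC(C)(C)[C@H]2C[C@@H]3O[C@]13C | intermediate (not isolated)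
10 | cis-fused allylic alcohol, 7-OH on the CH3-20 face, C8=C9 | CC1=C[C@@]2(C)CCCC(C)(C)[C@H]2C[C@@H]1O | intermediate
11 | ketene N,O-acetal of 10 (O-C(=CH2)NMe2 on C7) | CC1=C[C@@]2(C)CCCC(C)(C)[C@H]2C[C@@H]1OC(=C)N(C)C | intermediate (not isolated)
12 | N,N-dimethylamide, CH2CONMe2 on C9 cis to CH3-20, C7=C8 | CN(C)C(=O)C[C@@H]1[C@@]2(C)CCCC(C)(C)[C@H]2CC=C1C | intermediate
13 | cyclic iminium ether (O on C8 cis to C11) as trifluoroacetate | C[N+](C)=C1C[C@@H]2[C@@]3(C)CCCC(C)(C)[C@H]3CC[C@]2(C)O1.[O-]C(=O)C(F)(F)F | intermediate (not isolated)
14 | cis-fused γ-lactone C8–O–C12(=O), CH3-17 trans to C11 | O=C1C[C@@H]2[C@@]3(C)CCCC(C)(C)[C@H]3CC[C@]2(C)O1 | intermediate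
15 | γ-lactol of 14 (anomer mixture) | OC1C[C@@H]2[C@@]3(C)CCCC(C)(C)[C@H]3CC[C@]2(C)O1 | intermediate
16 | methyl enol ether C12=C13–OMe (E/Z mixture) with free 8-hydroxyl | COC=CC[C@@H]1[C@@]2(C)CCCC(C)(C)[C@H]2CC[C@]1(C)O | intermediate (not isolated)
17 | δ-lactol, C13 hemiacetal closed onto the 8-oxygen (anomer mixture) | OC1CC[C@@H]2[C@@]3(C)CCCC(C)(C)[C@H]3CC[C@]2(C)O1 | intermediate
18 | 8-hydroxy terminal alkyne, but-3-ynyl chain on C9 | C#CCC[C@@H]1[C@@]2(C)CCCC(C)(C)[C@H]2CC[C@]1(C)O | intermediate
19 | (E)-alkenyldimethylalane, Al on C14 cis to the C13 methyl, 8-O–AlMe2 | C[Al](C)/C=C(\C)CC[C@@H]1[C@@]2(C)CCCC(C)(C)[C@H]2CC[C@]1(C)O[Al](C)C | intermediate (not isolated)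
20 | (13E)-8,15-diol of the target skeleton | OC/C=C(\C)CC[C@@H]1[C@@]2(C)CCCC(C)(C)[C@H]2CC[C@]1(C)O | intermediate
21 | CNP0268033.2, (2E)-5-[(1R,2S,4aR,8aS)-2-hydroxy-2,5,5,8a-tetramethyldecahydronaphthalen-1-yl]-3-methylpent-2-en-1-yl acetate | CC(=O)OC/C=C(\C)CC[C@@H]1[C@@]2(C)CCCC(C)(C)[C@H]2CC[C@]1(C)O | target

**Totals**

Total steps: 13. Longest linear sequence: 13 steps from (S)-carvone.

**Steps most likely to fail**

1. Step 5 (proposed new method). What may go wrong: the C4 radical is reduced before it meets nickel (net hydrogenation of the isopropenyl group), the carbon–iodine bond is reduced, or the two ends couple between molecules instead of closing the ring. Fallback with known chemistry, setting out from 1 and coming back at 8: the three-carbon arm is put on C4 first and ring A is then closed at the other end, C10–C1, by enolate alkylation. Carvone 1 is methylated (LiN(i-Pr)2, MeI) to 6-methylcarvone F1 and epoxidised (H2O2, NaOH) to the trans epoxy ketone F2. Its isopropenyl group is hydroalkylated intermolecularly with 1-chloro-3-iodopropane under the established Mn(dpm)3/Ni(acac)2/PhSiH3 conditions to the chloro epoxy ketone F3, which carries C(CH3)2CH2CH2CH2Cl on C5. The potassium enolate of F3 (KN(SiMe3)2, NaI cat., THF) should then alkylate C10 intramolecularly to give 8. A(1,2) strain with the enolate methyl should hold the C5 arm axial, so the arm should reach C10 from its own face and give the cis fusion.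

2. Step 6. What may go wrong: hydrazone formation at a carbonyl flanked by two fully substituted carbons is too slow, and hydrazine opens the oxirane instead. Fallback, setting out from 8 and coming back at 10: the ketone is reduced (NaBH4, MeOH) to the epoxy alcohol F4 and acylated with 1,1′-thiocarbonyldiimidazole (DMAP, ClCH2CH2Cl, reflux) to the thiocarbonylimidazolide F5. Treatment with Bu3SnH/AIBN (toluene, 80 °C) generates the C9 radical, which opens the oxirane at C8–O; the C7 alkoxyl radical is reduced to allylic alcohol 10 with the C7–O bond intact (Barton-type radical fragmentation of an epoxy alcohol).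

3. Step 8. What may go wrong: in the free C8 cation a 1,2-hydride shift from C9 followed by methyl migration from C10, or simple loss of a proton, competes with capture by the amide. Fallback, setting out from 12 and coming back at 14: iodolactonisation of the amide (I2, THF/H2O) proceeds through an iodonium ion instead of a free cation and adds anti, giving the iodolactone F6 with the oxygen on C8 cis to the C11 arm and iodine on C7. Radical deiodination (Bu3SnH, AIBN, toluene, 80 °C) then gives lactone 14.

**Further compounds**

F1 | step 5 | 6-methylcarvone, C6 epimer mixture (trans epimer drawn) | CC1=CC[C@H](C(C)=C)[C@@H](C)C1=O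
F2 | step 5 | 2,3-epoxide of 6-methylcarvone, oxirane trans to isopropenyl | O=C1[C@@]2(C)O[C@H]2C[C@H](C(C)=C)[C@H]1C
F3 | step 5 | epoxy ketone with 5-chloro-2-methylpentan-2-yl group on C5 | O=C1[C@@]2(C)O[C@H]2C[C@H](C(C)(C)CCCCl)[C@H]1C
F4 | step 6 | bicyclic 7,8-epoxy-9-ol (C9 epimer mixture) | OC1[C@@]2(C)CCCC(C)(C)[C@H]2C[C@@H]3O[C@]13C
F5 | step 6 | O-(imidazol-1-ylthiocarbonyl) derivative of F4 | S=C(OC1[C@@]2(C)CCCC(C)(C)[C@H]2C[C@@H]3O[C@]13C)n1ccnc1
F6 | step 8 | 7-iodo cis-fused γ-lactone, iodine trans to the lactone oxygen | O=C1C[C@@H]2[C@@]3(C)CCCC(C)(C)[C@H]3C[C@@H](I)[C@]2(C)O1
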